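**Assumption:** locants follow germacrane numbering (ring C1–C10; C4 carries the methyl and hydroxyl, C7 the isopropyl, C8 the ester; alkenes C1=C10 and C5=C6), so the target is the (4R,7S,8S,1(10)E,5E) isomer.

**Retrosynthetic overview**
1. C8–O ester: made last from the (8S)-alcohol 14 and O-acetylvanillic acid 15.
2. C8 carbinol ← ketone ← secondary nitro group: C8 is the carbon of nitromethane, used twice as a nitronate (an acyl anion equivalent, i.e. a carbonyl 1,1-dianion).
3. C8–C9: closes the only carbocycle (ten-membered, step 7) by nitronate attack on the π-allyl palladium of an E-allylic carbonate.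
4. C7–C8 (key bond, step 4): nitronate attack on the π-allyl palladium of a Z-vinyl epoxide; this transfers the epoxide chirality to C7, sets the E-5,6-alkene and frees C4–OH.
5. Vinyl epoxide ← Sharpless epoxidation of geraniol (oxirane made in step 1, opened in step 4), oxidation, Z-Wittig; the arene is bought.

**Route**

Step 1
Reactants: 1 geraniol
Product: 2 [(2R,3R)-3-methyl-3-(4-methylpent-3-en-1-yl)oxiran-2-yl]methanol
Conditions: Ti(OiPr)4 (5 mol%), D-(−)-diethyl tartrate (7 mol%), t-BuOOH, 4 Å molecular sieves, CH2Cl2, −20 °C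
Reagents that add atoms: tert-butyl hydroperoxide, CC(C)(C)OO
Why: Katsuki–Sharpless asymmetric epoxidation of the allylic alcohol only; the D-(−)-tartrate delivers oxygen to the face that gives the (2R,3R) epoxide, which fixes C4 (R) and the C5 centre that later controls C7.

Step 2
Reactants: 2 [(2R,3R)-3-methyl-3-(4-methylpent-3-en-1-yl)oxiran-2-yl]methanol
Product: 3 (2S,3R)-3-methyl-3-(4-methylpent-3-en-1-yl)oxirane-2-carbaldehyde
Conditions: TEMPO (10 mol%), PhI(OAc)2, CH2Cl2, rt
Reagents that add atoms: none
Why: Oxoammonium (TEMPO) oxidation of a primary alcohol to the aldehyde under near-neutral conditions that leave the epoxide, its α-centre and the trisubstituted alkene untouched (the descriptor changes only through CIP priority).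

Step 3
Reactants: 3 (2S,3R)-3-methyl-3-(4-methylpent-3-en-1-yl)oxirane-2-carbaldehyde; 4 isobutyltriphenylphosphonium bromide
Product: 6 (2R,3R)-2-methyl-2-(4-methylpent-3-en-1-yl)-3-[(1Z)-3-methylbut-1-en-1-yl]oxirane, via isobutylidenetriphenylphosphorane 5 (not isolated)
Conditions: KN(SiMe3)2, THF, −78 °C; then 3, −78 °C to rt
Reagents that add atoms: none
Why: Wittig olefination with a non-stabilised ylide under lithium-free conditions is Z-selective (kinetic cis-oxaphosphetane), and this Z geometry is what later places the nucleophile on the correct face of C7 (any E isomer would give the 7-epimer and is removed here).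

Step 4
Reactants: 6 (2R,3R)-2-methyl-2-(4-methylpent-3-en-1-yl)-3-[(1Z)-3-methylbut-1-en-1-yl]oxirane; 7 nitromethane
Product: 8 (6R,7E,9S)-2,6,10-trimethyl-9-(nitromethyl)undeca-2,7-dien-6-ol
Conditions: Pd(PPh3)4 (5 mol%), MeNO2 (20 equiv), THF, rt
Reagents that add atoms: none
Why: Tsuji–Trost allylic alkylation under neutral conditions: zerovalent palladium opens the allylic C5–O bond with inversion, the C4 alkoxide so formed deprotonates nitromethane, and the nitronate (an acyl anion equivalent for C8) attacks the distal terminus C7 anti to palladium (C5 is neopentylic and flanked by the alkoxide), so that with the Z-alkene (isopropyl anti and C4 syn in the π-allyl) C7 is formed S with net retention of the oxygen face, C5=C6 comes out E and the 4R tertiary alcohol is released.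

Step 5
Reactants: 8 (6R,7E,9S)-2,6,10-trimethyl-9-(nitromethyl)undeca-2,7-dien-6-ol
Product: 9 (2E,6R,7E,9S)-2,6,10-trimethyl-9-(nitromethyl)undeca-2,7-diene-1,6-diol
Conditions: SeO2 (0.3 equiv), t-BuOOH, salicylic acid (cat.), CH2Cl2, 0 °C to rt
Reagents that add atoms: tert-butyl hydroperoxide, CC(C)(C)OO; SeO2 (catalytic oxygen carrier), O=[Se]=O
Why: SeO2 allylic oxidation (ene reaction then 2,3-sigmatropic shift) selects the E-methyl of the electron-rich trisubstituted alkene, as it does for linalool, creating C9–OH with the E-1(10) geometry while the hindered 5,6-alkene and the nitro group are left alone.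

Step 6
Reactants: 9 (2E,6R,7E,9S)-2,6,10-trimethyl-9-(nitromethyl)undeca-2,7-diene-1,6-diol
Product: 10 (2E,6R,7E,9S)-6-hydroxy-2,6,10-trimethyl-9-(nitromethyl)undeca-2,7-dien-1-yl methyl carbonate
Conditions: ClCO2Me, pyridine, CH2Cl2, 0 °C
Reagents that add atoms: methyl chloroformate, COC(=O)Cl
Why: Chemoselective acylation of the primary allylic alcohol over the tertiary one gives an allylic carbonate that ionises readily with zerovalent palladium and supplies its own methoxide base.

Step 7
Reactants: 10 (2E,6R,7E,9S)-6-hydroxy-2,6,10-trimethyl-9-(nitromethyl)undeca-2,7-dien-1-yl methyl carbonate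
Product: 11 (4R,7S)-8-nitrogermacra-1(10)E,5E-dien-4-ol (both C8 epimers)
Conditions: Pd2(dba)3·CHCl3 (5 mol%), dppe (12 mol%), THF, 0.002 M by slow addition, 60 °C
Reagents that add atoms: none
Why: Proposed new method: intramolecular Tsuji–Trost alkylation in which zerovalent palladium ionises the carbonate, the liberated methoxide deprotonates the primary nitro group (far more acidic than the tertiary alcohol) and the nitronate carbon C8 closes the ten-membered ring at the primary terminus C9 (attack at C1 would need an eight-membered ring holding an E-alkene), the E geometry being kept because syn/anti exchange at the substituted terminus is slow; the closest known reactions are neutral palladium allylation of nitroalkanes by allylic carbonates and π-allyl palladium macrocyclisations of stabilised carbanions to ten- and eleven-membered rings.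

Step 8
Reactants: 11 (4R,7S)-8-nitrogermacra-1(10)E,5E-dien-4-ol
Product: 13 (4R,7S)-4-hydroxygermacra-1(10)E,5E-dien-8-one, via sodium nitronate 12 (not isolated)
Conditions: NaOMe, MeOH, 0 °C; then TiCl3, NH4OAc, H2O (pH 5–6), rt
Reagents that add atoms: water, O
Why: McMurry's reductive Nef reaction: trivalent titanium reduces the nitronate to the imine, which hydrolyses to the ketone at a buffered pH mild enough for the tertiary allylic alcohol and for the C7 centre (now α to the ketone, but enolisation toward the ring E-alkene is geometrically disfavoured).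

Step 9
Reactants: 13 (4R,7S)-4-hydroxygermacra-1(10)E,5E-dien-8-one
Product: 14 (4R,7S,8S)-germacra-1(10)E,5E-diene-4,8-diol
Conditions: (R)-2-methyl-CBS-oxazaborolidine (20 mol%), catecholborane (3 equiv), toluene, −78 °C; pH 7 buffer work-up
Reagents that add atoms: none
Why: Corey–Bakshi–Shibata reduction under reagent control: the (R)-oxazaborolidine treats the α-branched C7 side as the large group and the C9 methylene as the small one and delivers hydride to the face that gives the 8S carbinol, while catecholborane at −78 °C does not hydroborate the alkenes.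

Step 10
Reactants: 14 (4R,7S,8S)-germacra-1(10)E,5E-diene-4,8-diol; 15 4-acetoxy-3-methoxybenzoic acid
Product: 17 (4R,7S,8S)-4-hydroxygermacra-1(10)E,5E-dien-8-yl 4-hydroxy-3-methoxybenzoate (target CNP0162316.1), via O-acetyl ester 16 (not isolated)
Conditions: DCC, DMAP (cat.), CH2Cl2, rt; then pyrrolidine, rt
Reagents that add atoms: none
Why: Steglich esterification acylates only the secondary C8 hydroxyl (the tertiary C4–OH is inert) with retention at C8, and aminolysis by pyrrolidine then removes the much more reactive phenolic acetate without touching the hindered benzoate.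

**Compound list**
1 | geraniol, (2E)-3,7-dimethylocta-2,6-dien-1-ol | CC(C)=CCC/C(C)=C/CO | starting material
2 | [(2R,3R)-3-methyl-3-(4-methylpent-3-en-1-yl)oxiran-2-yl]methanol | CC(C)=CCC[C@@]1(C)O[C@@H]1CO | intermediate
3 | (2S,3R)-3-methyl-3-(4-methylpent-3-en-1-yl)oxirane-2-carbaldehyde | CC(C)=CCC[C@@]1(C)O[C@@H]1C=O | intermediate
4 | isobutyltriphenylphosphonium bromide | CC(C)C[P+](c1ccccc1)(c1ccccc1)c1ccccc1.[Br-] | starting material
5 | isobutylidenetriphenylphosphorane | CC(C)C=P(c1ccccc1)(c1ccccc1)c1ccccc1 | intermediate (not isolated)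
6 | (2R,3R)-2-methyl-2-(4-methylpent-3-en-1-yl)-3-[(1Z)-3-methylbut-1-en-1-yl]oxirane | CC(C)=CCC[C@@]1(C)O[C@@H]1/C=C\C(C)C | intermediate
7 | nitromethane | C[N+](=O)[O-] | starting material
8 | (6R,7E,9S)-2,6,10-trimethyl-9-(nitromethyl)undeca-2,7-dien-6-ol | CC(C)=CCC[C@@](C)(O)/C=C/[C@@H](C[N+](=O)[O-])C(C)C | intermediate
9 | (2E,6R,7E,9S)-2,6,10-trimethyl-9-(nitromethyl)undeca-2,7-diene-1,6-diol | OC/C(C)=C/CC[C@@](C)(O)/C=C/[C@@H](C[N+](=O)[O-])C(C)C | intermediate
10 | (2E,6R,7E,9S)-6-hydroxy-2,6,10-trimethyl-9-(nitromethyl)undeca-2,7-dien-1-yl methyl carbonate | COC(=O)OC/C(C)=C/CC[C@@](C)(O)/C=C/[C@@H](C[N+](=O)[O-])C(C)C | intermediate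
11 | (4R,7S)-8-nitrogermacra-1(10)E,5E-dien-4-ol, both C8 epimers | [O-][N+](=O)C1C/C(C)=C/CC[C@@](C)(O)/C=C/[C@@H]1C(C)C | intermediate
12 | sodium nitronate of 11 | [Na+].[O-][N+]([O-])=C1C/C(C)=C/CC[C@@](C)(O)/C=C/[C@@H]1C(C)C | intermediate (not isolated)
13 | (4R,7S)-4-hydroxygermacra-1(10)E,5E-dien-8-one | O=C1C/C(C)=C/CC[C@@](C)(O)/C=C/[C@@H]1C(C)C | intermediate
14 | (4R,7S,8S)-germacra-1(10)E,5E-diene-4,8-diol | O[C@H]1C/C(C)=C/CC[C@@](C)(O)/C=C/[C@@H]1C(C)C | intermediate
15 | 4-acetoxy-3-methoxybenzoic acid | COc1cc(C(=O)O)ccc1OC(C)=O | starting material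
16 | (4R,7S,8S)-4-hydroxygermacra-1(10)E,5E-dien-8-yl 4-acetoxy-3-methoxybenzoate | COc1cc(C(=O)O[C@H]2C/C(C)=C/CC[C@@](C)(O)/C=C/[C@@H]2C(C)C)ccc1OC(C)=O | intermediate (not isolated)
17 | (4R,7S,8S)-4-hydroxygermacra-1(10)E,5E-dien-8-yl 4-hydroxy-3-methoxybenzoate | COc1cc(C(=O)O[C@H]2C/C(C)=C/CC[C@@](C)(O)/C=C/[C@@H]2C(C)C)ccc1O | target

**Total step count:** 10. **Longest linear sequence:** 10 steps (geraniol 1 to target 17).

**Three steps most likely to fail**

Step 4 (key bond). The nitronate must attack the isopropyl-bearing allyl terminus; β-hydride loss to a diene or attack at C5 would end the route. The fallback sets out from epoxy alcohol 2 and forms the C6–C7 bond by conjugate addition instead. PPh3/CCl4 converts 2 into (2R,3S)-3-(chloromethyl)-2-methyl-2-(4-methylpent-3-en-1-yl)oxirane F1. n-BuLi (3 equiv, THF, −78 °C) opens the ring and eliminates chloride to give (3R)-3,7-dimethyloct-6-en-1-yn-3-ol F2 with the carbinol centre untouched. Pinacolborane with Cp2ZrHCl (cat.) gives the E-alkenyl pinacolboronate F3. Rh(acac)(C2H4)2 with the BINAP antipode that delivers the 7S centre (KOH, dioxane/H2O) then adds F3 to (E)-4-methyl-1-nitropent-1-ene F4, itself made from isobutyraldehyde and nitromethane 7 by Henry condensation and dehydration. This gives nitro dienol 8, where the route is rejoined.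

Step 7 (ring closure). The ten-membered ring may lose out to oligomers, or to O-allylation by the free C4 hydroxyl giving a tetrahydrofuran. The fallback sets out from carbonate 10 and changes the substrate to a protected series. 1-(Trimethylsilyl)imidazole in CH2Cl2 gives the C4-O-trimethylsilyl ether of 10 F5. The same palladium ring closure on this hydroxyl-free, less polar chain gives the C4-O-trimethylsilyl ether of 11 F6. K2CO3 in MeOH removes the silyl group and the route is rejoined at nitro macrocycle 11.

Step 9 (C8 configuration). The conformation of the macrocyclic ketone may override the catalyst and give mainly the 8R alcohol. The fallback sets out from ketone 13 and sets C8 by inversion instead of retention. LiBH(s-Bu)3 (THF, −78 °C) or the (S)-CBS catalyst, whichever gives the 8R epimer cleanly, forms (4R,7S,8R)-germacra-1(10)E,5E-diene-4,8-diol F7. Mitsunobu esterification of F7 with acid 15 (PPh3, diisopropyl azodicarboxylate, toluene, 0 °C) inverts C8 and arrives at O-acetyl ester 16, which is deacetylated with pyrrolidine as in step 10.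

**Further compounds**
F1 | step 4 | (2R,3S)-3-(chloromethyl)-2-methyl-2-(4-methylpent-3-en-1-yl)oxirane | CC(C)=CCC[C@@]1(C)O[C@@H]1CCl
F2 | step 4 | (3R)-3,7-dimethyloct-6-en-1-yn-3-ol | CC(C)=CCC[C@@](C)(O)C#C
F3 | step 4 | (1E,3R)-3,7-dimethyl-1-(4,4,5,5-tetramethyl-1,3,2-dioxaborolan-2-yl)octa-1,6-dien-3-ol | CC(C)=CCC[C@@](C)(O)/C=C/B1OC(C)(C)C(C)(C)O1
F4 | step 4 | (E)-4-methyl-1-nitropent-1-ene | CC(C)/C=C/[N+](=O)[O-]
F5 | step 7 | C4-O-trimethylsilyl ether of 10 | COC(=O)OC/C(C)=C/CC[C@@](C)(O[Si](C)(C)C)/C=C/[C@@H](C[N+](=O)[O-])C(C)C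
F6 | step 7 | C4-O-trimethylsilyl ether of 11 | [O-][N+](=O)C1C/C(C)=C/CC[C@@](C)(O[Si](C)(C)C)/C=C/[C@@H]1C(C)C
F7 | step 9 | (4R,7S,8R)-germacra-1(10)E,5E-diene-4,8-diol | O[C@@H]1C/C(C)=C/CC[C@@](C)(O)/C=C/[C@@H]1C(C)C
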